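Atom labels: ring A is the dimethoxybenzene ring (C4a, C5–C8, C8a). Ring B is C1 (bears ring C, the guaiacyl group), C2 (bears C9, the CH2OH), C3 (bears C10, the CHO), C4, C4a and C8a.
Enabling feature: C1 and C4 of ring B sit on the neighbouring ring A carbons C8a and C4a, and the 6,7-dimethoxy pattern makes these two carbons equivalent. Ring A can therefore enter as symmetric 4,5-dimethoxybenzyne, and either orientation gives the same product.
Key disconnection: C1–C8a and C4–C4a are formed together by [4+2] addition of the aryne to an acyclic 1-aryl-2-acyl-3-(diethoxymethyl)buta-1,3-diene whose C9 acyl group carries a camphorsultam. Ring B is the only ring made (rings A and C are bought), and C1 is set here.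
Diene: C2–C3 comes from Stille coupling of 2-bromoacrolein diethyl acetal with the α-stannyl enoyl sultam, which is made by syn hydrostannation of the arylpropynoyl sultam (vanillin, Corey–Fuchs, CO2).
After ring closure: the alkene is shifted from C2=C3 to C3=C4 through the dienolate, C2 is equilibrated to the 1,2-trans isomer, LiAlH4 turns C9 into CH2OH with recovery of the auxiliary, and one acid step frees the C10 aldehyde and the phenol.

Key step: step 9

Assumption: no tested model predicts the facial sense for a sultam placed on C2 of such a diene. The route uses whichever enantiomer of 2,10-camphorsultam proves to lead to the (1S) adduct. The two enantiomers of the sultam are equally available.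

Step 1
Reactants: 1 vanillin (4-hydroxy-3-methoxybenzaldehyde)
Product: 2 3-methoxy-4-(methoxymethoxy)benzaldehyde
Conditions: MOMCl, i-Pr2NEt, CH2Cl2, 0 °C to rt
Reagents that add atoms: chloromethyl methyl ether, COCCl
Why: Williamson-type O-alkylation of the phenoxide gives a MOM acetal that withstands n-BuLi, zerovalent palladium, fluoride, amide bases and LiAlH4 and leaves in the final acid step.

Step 2
Reactants: 2 3-methoxy-4-(methoxymethoxy)benzaldehyde
Product: 3 4-(2,2-dibromovinyl)-2-methoxy-1-(methoxymethoxy)benzene
Conditions: CBr4, PPh3, CH2Cl2, 0 °C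
Reagents that add atoms: carbon tetrabromide, BrC(Br)(Br)Br
Why: Corey–Fuchs dibromoolefination (Wittig reaction of Ph3P=CBr2 made in the flask) is routine for electron-rich benzaldehydes and adds the carbon that becomes C2 next to the former aldehyde carbon C1.

Step 3
Reactants: 3 4-(2,2-dibromovinyl)-2-methoxy-1-(methoxymethoxy)benzene
Product: 5 3-[3-methoxy-4-(methoxymethoxy)phenyl]prop-2-ynoic acid, via lithium arylacetylide 4 (not isolated)
Conditions: n-BuLi (2.2 equiv), THF, −78 °C; CO2, −78 °C to rt; cold 1 M HCl to pH 3
Reagents that add atoms: carbon dioxide, O=C=O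
Why: In the second stage of the Corey–Fuchs sequence, Br/Li exchange, loss of LiBr and deprotonation give the acetylide, whose carboxylation installs C9, and the brief cold work-up at pH 3 leaves the MOM ether untouched.

Step 4
Reactants: 5 3-[3-methoxy-4-(methoxymethoxy)phenyl]prop-2-ynoic acid; 6 2,10-camphorsultam (the enantiomer that gives the (1S) adduct in step 9)
Product: 8 N-{3-[3-methoxy-4-(methoxymethoxy)phenyl]prop-2-ynoyl}-2,10-camphorsultam, via pivalic mixed anhydride 7 (not isolated)
Conditions: t-BuCOCl, Et3N, THF, −20 °C; then 6, LiCl, −20 °C to rt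
Reagents that add atoms: none
Why: N-acylation through the mixed anhydride, with attack at the less hindered alkynoyl carbonyl group and LiCl/Et3N activation of the sulfonamide N–H, avoids the HCl of an acid chloride route that would endanger the MOM ether and the triple bond.

Step 5
Reactants: 8 N-{3-[3-methoxy-4-(methoxymethoxy)phenyl]prop-2-ynoyl}-2,10-camphorsultam
Product: 9 N-{(E)-3-[3-methoxy-4-(methoxymethoxy)phenyl]-2-(tributylstannyl)prop-2-enoyl}-2,10-camphorsultam (aryl cis to C=O)
Conditions: Bu3SnH (slow addition), Pd(PPh3)4 (cat.), THF, 0 °C to rt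
Reagents that add atoms: tributyltin hydride, CCCC[SnH](CCCC)CCCC
Why: Palladium-catalysed hydrostannation of an arylpropynoyl system is a syn addition that puts hydride on the β-carbon C1 and tin on the α-carbon C2, so the aryl group ends up cis to the carbonyl group and trans to tin.

Step 6
Reactants: 10 acrolein diethyl acetal (3,3-diethoxyprop-1-ene)
Product: 11 2,3-dibromo-1,1-diethoxypropane (racemic)
Conditions: Br2, CH2Cl2, −10 °C
Reagents that add atoms: bromine, BrBr
Why: Electrophilic anti addition of bromine to the monosubstituted alkene is fast at low temperature and spares the acetal, and the new stereocentre is destroyed again in step 7, so the racemate serves.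

Step 7
Reactants: 11 2,3-dibromo-1,1-diethoxypropane
Product: 12 2-bromo-3,3-diethoxyprop-1-ene
Conditions: KOt-Bu (1.0 equiv), THF, 0 °C
Reagents that add atoms: none
Why: E2 dehydrobromination removes the more acidic hydrogen geminal to bromine and next to the acetal together with the primary bromide, and one equivalent of base stops the reaction before a second elimination to the alkyne.

Step 8
Reactants: 9 N-{(E)-3-aryl-2-(tributylstannyl)prop-2-enoyl}camphorsultam; 12 2-bromo-3,3-diethoxyprop-1-ene
Product: 13 N-{(2Z)-3-(diethoxymethyl)-2-[3-methoxy-4-(methoxymethoxy)benzylidene]but-3-enoyl}-2,10-camphorsultam (aryl cis to C=O and trans to C3)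
Conditions: Pd(PPh3)4 (cat.), CuI (cat.), CsF (2 equiv), DMF, 45 °C
Reagents that add atoms: none
Why: In this Stille coupling, CuI (tin-to-copper exchange) and fluoride (removal of tin as Bu3SnF) speed up the slow transmetallation of the hindered α-stannyl enoyl unit, and retention at both sp2 carbons keeps the aryl group on the outside of the new diene.

Step 9
Reactants: 13 N-dienoyl camphorsultam; 14 4,5-dimethoxy-2-(trimethylsilyl)phenyl trifluoromethanesulfonate
Product: 16 N-{(1S)-3-(diethoxymethyl)-6,7-dimethoxy-1-[3-methoxy-4-(methoxymethoxy)phenyl]-1,4-dihydronaphthalene-2-carbonyl}-2,10-camphorsultam, via 4,5-dimethoxybenzyne 15 (not isolated)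
Conditions: CsF (4 equiv), 14 (2 equiv, slow addition), MeCN–toluene, 25–40 °C
Reagents that add atoms: none
Why: Proposed new method: fluoride attack on silicon with loss of triflate releases aryne 15, whose very low LUMO lets it add suprafacially to the s-cis conformer of 13 in one concerted but asynchronous event (C4–C4a bonding running ahead of C1–C8a), so ring B closes by intermolecular [4+2] cycloaddition with both new bonds formed together. The closest known reaction type is the Diels–Alder reaction of fluoride-generated arynes with acyclic dienes, including pentadienoyl camphorsultams that carry the auxiliary on the diene terminus, whereas facial control from an acyl sultam on C2 of a 1-aryl diene has not been shown. C1 is the only new stereocentre and is fixed by the diene face that is attacked: the C9 carbonyl group, wedged between the cis aryl group on C1 and the acetal on C3, has to twist out of the diene plane, its C=O stays anti to the SO2 group, and the bornane cage then covers one face so that 15 enters from the other. Regioselectivity is not needed because 15 is symmetric. Periselectivity is needed against a styrene-type [4+2] through ring C, an ene reaction and a [2+2] addition, and it is secured by the outside position of the aryl group and the 2,3-disubstitution (both favour a cisoid diene), by the aromaticity that the ring C path would cost, and by the single allylic hydrogen C10–H, which allylic strain holds near the diene plane and so out of alignment for transfer. The diethyl acetal and the MOM ether are inert to CsF, which a silyl ether at C10 might not be.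

Step 10
Reactants: 16 (1S)-1,4-dihydronaphthalene-2-carbonyl sultam
Product: 18 N-{(1S,2S)-3-(diethoxymethyl)-6,7-dimethoxy-1-[3-methoxy-4-(methoxymethoxy)phenyl]-1,2-dihydronaphthalene-2-carbonyl}-2,10-camphorsultam (1,2-cis), via sodium dienolate 17 (not isolated)
Conditions: NaN(SiMe3)2 (1.1 equiv), degassed THF, −78 °C; AcOH in THF, −78 °C
Reagents that add atoms: none
Why: In this deconjugative protonation of an extended enolate, the C4 hydrogens (benzylic and γ to the acyl group) are the most acidic and the dienolate is protonated kinetically at its α-carbon C2, which moves the alkene into conjugation with ring A at C3–C4, and because the proton arrives on the face away from the pseudoaxial C1 aryl group the acyl group is pushed to the aryl side, so the 1,2-cis epimer should prevail (any trans epimer formed alongside is carried on with it).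

Step 11
Reactants: 18 (1S,2S)-cis-1,2-dihydronaphthalene-2-carbonyl sultam
Product: 19 N-{(1S,2R)-3-(diethoxymethyl)-6,7-dimethoxy-1-[3-methoxy-4-(methoxymethoxy)phenyl]-1,2-dihydronaphthalene-2-carbonyl}-2,10-camphorsultam (1,2-trans)
Conditions: DBU (0.2 equiv), toluene, rt, Ar
Reagents that add atoms: none
Why: In this base-catalysed epimerisation under thermodynamic control, DBU reversibly removes the doubly activated C2–H, reprotonation at C2 is faster than at C4, and the trans isomer is the sink because only it can hold both the C1 aryl and the C2 acyl group pseudoaxial, free of the peri contact with H8 and of allylic strain against the C3 acetal, while conjugation with ring A keeps the alkene at C3–C4.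

Step 12
Reactants: 19 (1S,2R)-trans-1,2-dihydronaphthalene-2-carbonyl sultam
Product: 20 {(1S,2R)-3-(diethoxymethyl)-6,7-dimethoxy-1-[3-methoxy-4-(methoxymethoxy)phenyl]-1,2-dihydronaphthalen-2-yl}methanol
Conditions: LiAlH4, THF, 0 °C; aq KNaC4H4O6 work-up
Reagents that add atoms: none
Why: Reductive cleavage of an N-acyl sultam with LiAlH4 is the standard way to the primary alcohol with recovery of the auxiliary, the acetal, MOM ether and styrene-type alkene are inert, and C2 already holds its more stable configuration.

Step 13
Reactants: 20 {(1S,2R)-3-(diethoxymethyl)-1-aryl-6,7-dimethoxy-1,2-dihydronaphthalen-2-yl}methanol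
Product: 21 (3R,4S)-4-(4-hydroxy-3-methoxyphenyl)-3-(hydroxymethyl)-6,7-dimethoxy-3,4-dihydronaphthalene-2-carbaldehyde (1S,2R in the labels used here)
Conditions: 2 M aq HCl, THF, 40 °C
Reagents that add atoms: water, O
Why: Acid hydrolysis removes both acetal-type groups in one operation, the allylic diethyl acetal ionising first to the ring A conjugated enal and the phenolic MOM ether following, so no late oxidation is needed, over-oxidation of a 1,4-diol to the lactone cannot arise, and neither stereocentre is touched since C1–H does not ionise and C2–H cannot enolise through the cross-conjugated enal.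

Compound list
1 | vanillin (4-hydroxy-3-methoxybenzaldehyde) | COc1cc(C=O)ccc1O | starting material
2 | 3-methoxy-4-(methoxymethoxy)benzaldehyde | COCOc1ccc(C=O)cc1OC | intermediate
3 | 4-(2,2-dibromovinyl)-2-methoxy-1-(methoxymethoxy)benzene | COCOc1ccc(C=C(Br)Br)cc1OC | intermediate
4 | lithium [3-methoxy-4-(methoxymethoxy)phenyl]acetylide (not isolated) | COCOc1ccc(C#C[Li])cc1OC | intermediate
5 | 3-[3-methoxy-4-(methoxymethoxy)phenyl]prop-2-ynoic acid | COCOc1ccc(C#CC(=O)O)cc1OC | intermediate
6 | 2,10-camphorsultam (one enantiomer; the SMILES omit its stereocentres here and in every compound that carries it) | CC1(C)C2CCC13CS(=O)(=O)NC3C2 | starting material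
7 | arylpropynoic pivalic mixed anhydride (not isolated) | COCOc1ccc(C#CC(=O)OC(=O)C(C)(C)C)cc1OC | intermediate
8 | N-(arylpropynoyl)camphorsultam | CC1(C)C2CCC13CS(=O)(=O)N(C3C2)C(=O)C#Cc4ccc(OCOC)c(OC)c4 | intermediate
9 | N-[(E)-3-aryl-2-(tributylstannyl)prop-2-enoyl]camphorsultam | CC1(C)C2CCC13CS(=O)(=O)N(C3C2)C(=O)/C([Sn](CCCC)(CCCC)CCCC)=C\c4ccc(OCOC)c(OC)c4 | intermediate
10 | acrolein diethyl acetal | C=CC(OCC)OCC | starting material
11 | 2,3-dibromo-1,1-diethoxypropane (racemic) | CCOC(OCC)C(Br)CBr | intermediate
12 | 2-bromo-3,3-diethoxyprop-1-ene | C=C(Br)C(OCC)OCC | intermediate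
13 | N-dienoyl camphorsultam, (2Z), aryl trans to C3 | CC1(C)C2CCC13CS(=O)(=O)N(C3C2)C(=O)/C(C(=C)C(OCC)OCC)=C\c4ccc(OCOC)c(OC)c4 | intermediate
14 | 4,5-dimethoxy-2-(trimethylsilyl)phenyl trifluoromethanesulfonate | COc1cc(OS(=O)(=O)C(F)(F)F)c(cc1OC)[Si](C)(C)C | starting material
15 | 4,5-dimethoxybenzyne (not isolated) | COC1=CC#CC=C1OC | intermediate
16 | (1S)-1-aryl-3-(diethoxymethyl)-6,7-dimethoxy-1,4-dihydronaphthalene-2-carbonyl sultam | CC1(C)C2CCC13CS(=O)(=O)N(C3C2)C(=O)C4=C(C(OCC)OCC)Cc5cc(OC)c(OC)cc5[C@@H]4c6ccc(OCOC)c(OC)c6 | intermediate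
17 | sodium dienolate of 16 (C9=C2 and C3=C4, not isolated) | CC1(C)C2CCC13CS(=O)(=O)N(C3C2)C([O-])=C4C(C(OCC)OCC)=Cc5cc(OC)c(OC)cc5[C@@H]4c6ccc(OCOC)c(OC)c6.[Na+] | intermediate
18 | (1S,2S)-cis-1-aryl-3-(diethoxymethyl)-6,7-dimethoxy-1,2-dihydronaphthalene-2-carbonyl sultam | CC1(C)C2CCC13CS(=O)(=O)N(C3C2)C(=O)[C@@H]4C(C(OCC)OCC)=Cc5cc(OC)c(OC)cc5[C@@H]4c6ccc(OCOC)c(OC)c6 | intermediate
19 | (1S,2R)-trans-1-aryl-3-(diethoxymethyl)-6,7-dimethoxy-1,2-dihydronaphthalene-2-carbonyl sultam | CC1(C)C2CCC13CS(=O)(=O)N(C3C2)C(=O)[C@H]4C(C(OCC)OCC)=Cc5cc(OC)c(OC)cc5[C@@H]4c6ccc(OCOC)c(OC)c6 | intermediate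
20 | {(1S,2R)-3-(diethoxymethyl)-6,7-dimethoxy-1-[3-methoxy-4-(methoxymethoxy)phenyl]-1,2-dihydronaphthalen-2-yl}methanol | COCOc1ccc([C@H]2c3cc(OC)c(OC)cc3C=C(C(OCC)OCC)[C@@H]2CO)cc1OC | intermediate
21 | (3R,4S)-4-(4-hydroxy-3-methoxyphenyl)-3-(hydroxymethyl)-6,7-dimethoxy-3,4-dihydronaphthalene-2-carbaldehyde | COc1cc([C@H]2c3cc(OC)c(OC)cc3C=C(C=O)[C@@H]2CO)ccc1O | target

Total step count: 13. Longest linear sequence: 11 (steps 1–5 and 8–13, from vanillin).

Steps most likely to fail

**Step 9 (key step).**
- What may go wrong: the auxiliary lies further from the reacting termini than in the known cases, so it may shield the diene face only weakly. The aryne may also be diverted into hydrogen transfer (ene) or into addition through ring C.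
- Fallback: known chemistry only. It sets out from 13 and comes back at 19, and ring B is closed in two known stages instead of one.
- Commercial 2-bromo-4,5-dimethoxybenzaldehyde is methylenated (Wittig, Ph3P=CH2, THF) to 1-bromo-4,5-dimethoxy-2-vinylbenzene F1. Magnesium turnings in THF convert this into (4,5-dimethoxy-2-vinylphenyl)magnesium bromide F2.
- Chelation-controlled 1,4-addition of this Grignard reagent to the N-enoyl sultam unit of 13 (THF, −78 to −30 °C, CuBr·SMe2 as catalyst if needed; 13 made from the sultam enantiomer that delivers C1 and C2 as drawn in F4) forms C1–C8a and gives the bromomagnesium enolate F3. This reaction class is established for enoyl camphorsultams.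
- Quenching cold with aq NH4Cl on the same auxiliary-open face sets C2.
- Delivery of aryl and hydrogen to one face of the C1=C2 bond of 13, in which ring C is cis to the carbonyl group, corresponds to the 1,2-trans relation. The product is the open-chain triene N-{2-[(4,5-dimethoxy-2-vinylphenyl)(aryl)methyl]-3-(diethoxymethyl)but-3-enoyl}camphorsultam F4.
- Ring-closing metathesis of the styrene vinyl group with the 1,1-disubstituted alkene closes ring B at C3=C4 and gives 19 directly (second-generation Grubbs catalyst RuCl2(=CHPh)(PCy3)(H2IMes), toluene, 60 °C). Steps 10 and 11 are then not needed, and any C2 epimer joins at 18.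

**Step 11.**
- What may go wrong: the alkene may drift back into conjugation with the acyl group through protonation of the dienolate at C4. The cis/trans equilibrium may also be insufficiently one-sided at the acetal stage.
- Fallback: it sets out from 18 and comes back at 19. The alkene is locked before C2 is equilibrated.
- Mild hydrolysis of the labile allylic acetal (pyridinium tosylate cat., acetone–water, rt, MOM ether retained) gives the (1S,2S)-cis 3-formyl-1,2-dihydronaphthalene-2-carbonyl sultam F5. Its enal is held at C3=C4 by push–pull conjugation with the C7 methoxy group of ring A.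
- Catalytic Et3N or DBU in CH2Cl2 can then only epimerise C2, and gives the (1S,2R)-trans 3-formyl-1,2-dihydronaphthalene-2-carbonyl sultam F6.
- Re-acetalisation (HC(OEt)3, pyridinium tosylate cat., EtOH, rt) returns 19 for the LiAlH4 step.

**Step 8.**
- What may go wrong: transfer of the hindered, electron-poor alkenyl group from tin may be so slow that protodestannylation, homocoupling or loss of alkene geometry overtakes the coupling.
- Fallback: it sets out from 9 and 12 and comes back at 13, with the polarity of the coupling reversed.
- Iododestannylation of 9 (I2, CH2Cl2, 0 °C, retention) gives the N-[(E)-3-aryl-2-iodoprop-2-enoyl]camphorsultam F7.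
- Miyaura borylation of 12 (B2pin2, PdCl2(PPh3)2, PPh3, KOPh, toluene, 50 °C) gives 2-(3,3-diethoxyprop-1-en-2-yl)-4,4,5,5-tetramethyl-1,3,2-dioxaborolane F8.
- Suzuki–Miyaura coupling of the two (PdCl2(dppf), K3PO4, THF–water, 40 °C) forms C2–C3 with retention and gives 13.

Further compounds
F1 | step 9 | 1-bromo-4,5-dimethoxy-2-vinylbenzene | C=Cc1cc(OC)c(OC)cc1Br
F2 | step 9 | (4,5-dimethoxy-2-vinylphenyl)magnesium bromide | C=Cc1cc(OC)c(OC)cc1[Mg]Br
F3 | step 9 | bromomagnesium enolate from 1,4-addition to 13 | CC1(C)C2CCC13CS(=O)(=O)N(C3C2)C(O[Mg]Br)=C(C(=C)C(OCC)OCC)[C@H](c4cc(OC)c(OC)cc4C=C)c5ccc(OCOC)c(OC)c5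
F4 | step 9 | N-{2-[(4,5-dimethoxy-2-vinylphenyl)(aryl)methyl]-3-(diethoxymethyl)but-3-enoyl}camphorsultam, C1 and C2 as in 19 | CC1(C)C2CCC13CS(=O)(=O)N(C3C2)C(=O)[C@@H](C(=C)C(OCC)OCC)[C@H](c4cc(OC)c(OC)cc4C=C)c5ccc(OCOC)c(OC)c5
F5 | step 11 | (1S,2S)-cis-1-aryl-3-formyl-6,7-dimethoxy-1,2-dihydronaphthalene-2-carbonyl sultam | CC1(C)C2CCC13CS(=O)(=O)N(C3C2)C(=O)[C@@H]4C(C=O)=Cc5cc(OC)c(OC)cc5[C@@H]4c6ccc(OCOC)c(OC)c6
F6 | step 11 | (1S,2R)-trans-1-aryl-3-formyl-6,7-dimethoxy-1,2-dihydronaphthalene-2-carbonyl sultam | CC1(C)C2CCC13CS(=O)(=O)N(C3C2)C(=O)[C@H]4C(C=O)=Cc5cc(OC)c(OC)cc5[C@@H]4c6ccc(OCOC)c(OC)c6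
F7 | step 8 | N-[(E)-3-aryl-2-iodoprop-2-enoyl]camphorsultam | CC1(C)C2CCC13CS(=O)(=O)N(C3C2)C(=O)/C(I)=C\c4ccc(OCOC)c(OC)c4
F8 | step 8 | 2-(3,3-diethoxyprop-1-en-2-yl)-4,4,5,5-tetramethyl-1,3,2-dioxaborolane | C=C(B1OC(C)(C)C(C)(C)O1)C(OCC)OCC
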